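**Retrosynthetic overview**
- Target ⇒ last-step C-prenylation (Pd, exo face) of a tricyclic enolised acyl-dione that already holds four of the five stereocentres.
- Tricycle ⇒ monocyclic dearomatised acylphloroglucinol by one oxidative cascade. The triketone enol carbon, normally a nucleophile, is oxidised to an electrophilic α-acyl radical and bonded to the nucleophilic CH of the prenyl olefin. The tertiary radical then closes the cyclopentane onto a vinyl chloride, which emerges as the acetyl group.
- Dearomatised precursor ⇒ aromatic acylphloroglucinol by Pd-catalysed asymmetric dearomative prenylation; this sets the only catalyst-controlled stereocentre, and all others are relayed from it.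
- Aromatic precursor ⇒ 2-methylphloroglucinol + isobutyryl chloride + 1,3-dichlorobut-2-ene.
- Ring order: benzene ring (bought) → dearomatised cyclohexadienone → cyclopentanone ring of the bicyclo[3.2.1]octane → gem-dimethylcyclopentane (the last two in one flask).

Assumption: the commercial E/Z mixture of the dichlorobutene is used and its alkene geometry (destroyed in the cascade) is left undefined in SMILES; the chiral ligand is used as the enantiomer that delivers the R dienone; tricyclic compounds are numbered as tricyclo[5.3.1.0^{1,5}]undecanes, and the CIP descriptors were derived by hand from the SMILES, which are authoritative.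

**Step 1**
Reactants: 1 2-methylbenzene-1,3,5-triol (2-methylphloroglucinol); 2 2-methylpropanoyl chloride (isobutyryl chloride)
Product: 3 1-(2,4,6-trihydroxy-3-methylphenyl)-2-methylpropan-1-one
Conditions: AlCl3 (3.5 equiv), PhNO2/CH2Cl2, 0 °C to 60 °C; aq. HCl quench
Reagents that add atoms: 2-methylpropanoyl chloride (2), CC(C)C(Cl)=O
Why: Friedel–Crafts C-acylation (via O-acylation/Fries under AlCl3) of the electron-rich triol at one of its two equivalent free ring positions, the acyl group then deactivating the ring against a second acylation; no stereocentre is formed.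

**Step 2**
Reactants: 3 1-(2,4,6-trihydroxy-3-methylphenyl)-2-methylpropan-1-one; 4 1,3-dichlorobut-2-ene (E/Z mixture)
Product: 5 1-[3-(3-chlorobut-2-en-1-yl)-2,4,6-trihydroxy-5-methylphenyl]-2-methylpropan-1-one
Conditions: KOH (1.1 equiv), NaI (10 mol %), H2O–MeOH, 0 °C to rt; 4 (0.95 equiv) added slowly
Reagents that add atoms: 1,3-dichlorobut-2-ene (4), ClCC=C(C)Cl
Why: Phenolate C-alkylation (SN2 at the allylic chloride, the vinylic chloride being inert) at the only unsubstituted ring carbon, favoured in protic medium over O-alkylation and over dearomatising attack at the methyl-bearing carbon because it keeps the ring aromatic; no stereocentre is formed.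

**Step 3**
Reactants: 5 1-[3-(3-chlorobut-2-en-1-yl)-2,4,6-trihydroxy-5-methylphenyl]-2-methylpropan-1-one; 6 3-methylbut-2-en-1-yl acetate (prenyl acetate)
Product: 7 (6R)-2-(3-chlorobut-2-en-1-yl)-3,5-dihydroxy-6-methyl-6-(3-methylbut-2-en-1-yl)-4-(2-methylpropanoyl)cyclohexa-2,4-dien-1-one
Conditions: Pd2(dba)3 (2.5 mol %), DACH-phenyl Trost ligand (7.5 mol %, enantiomer giving the 6R configuration), Li2CO3 (1.0 equiv), 6 (1.0 equiv), THF, 25 °C
Reagents that add atoms: 3-methylbut-2-en-1-yl acetate (6), CC(=O)OCC=C(C)C
Why: Proposed new method: Tsuji–Trost asymmetric allylic dearomatisation in which the acylphloroglucinolate attacks the cationic (π-prenyl)palladium complex (formed from zerovalent palladium and 6) at its unsubstituted terminus through the less hindered methyl-bearing ring carbon, O-allylation being reversible under the catalysis and draining to the C-product, while the chiral pocket of the ligand selects one face of the flat nucleophile and so sets the R quaternary centre; the closest known reaction types are the Pd/Trost-ligand asymmetric allylic dearomatisation of 1-substituted 2-naphthols and the racemic Pd-catalysed dearomative allylation of acylphloroglucinols.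

**Step 4**
Reactants: 7 (6R)-2-(3-chlorobut-2-en-1-yl)-3,5-dihydroxy-6-methyl-6-(3-methylbut-2-en-1-yl)-4-(2-methylpropanoyl)cyclohexa-2,4-dien-1-one
Product: 9 (1S,3S,5R,7S)-3-acetyl-10-hydroxy-4,4,7-trimethyl-9-(2-methylpropanoyl)tricyclo[5.3.1.0^{1,5}]undec-9-ene-8,11-dione, via 3-epi-acetyl tricycle 8 (not isolated)
Conditions: Mn(OAc)3·2H2O (2.2 equiv), degassed AcOH (no copper salt), 25 °C; aqueous work-up; then TsOH·H2O (10 mol %), PhMe, 60 °C
Reagents that add atoms: water (hydrate water of Mn(OAc)3·2H2O and aqueous work-up), O
Why: Mn(OAc)3-based oxidative free-radical cyclisation in which trivalent manganese turns the normally nucleophilic enol carbon C2 of 7 into an electrophilic α-acyl radical (a one-electron enolonium equivalent) that attacks the nucleophilic CH terminus of the prenyl olefin 5-exo, the tether on the R quaternary carbon fixing both bridgeheads and only the exo tertiary radical being able to reach the side chain, after which a second 5-exo closure onto the chloroalkene gives an α-chloro radical that is oxidised to the chlorocarbenium ion and solvolysed to the methyl ketone, and acid-catalysed enolisation finally drains the acetyl epimer 8 into the less hindered 9 (acetyl on the convex face, trans to the cyclopentanone ring).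

**Step 5**
Reactants: 9 (1S,3S,5R,7S)-3-acetyl-10-hydroxy-4,4,7-trimethyl-9-(2-methylpropanoyl)tricyclo[5.3.1.0^{1,5}]undec-9-ene-8,11-dione; 6 3-methylbut-2-en-1-yl acetate (prenyl acetate)
Product: 10 (1R,3S,5R,7S,9S)-3-acetyl-4,4,7-trimethyl-9-(3-methylbut-2-en-1-yl)-9-(2-methylpropanoyl)tricyclo[5.3.1.0^{1,5}]undecane-8,10,11-trione (CNP0322535.2)
Conditions: Pd(PPh3)4 (5 mol %), Cs2CO3 (1.1 equiv), 6 (1.2 equiv), THF, 25 to 40 °C
Reagents that add atoms: 3-methylbut-2-en-1-yl acetate (6), CC(=O)OCC=C(C)C
Why: Tsuji–Trost allylation in which the soft triketone enolate attacks the (π-prenyl)palladium cation at its unhindered CH2 terminus through C9 (O-prenylation is reversible under the catalysis and drains to the C-prenyl product) from the exo face of the bicyclo[3.2.1]octene, anti to the two-carbon bridge, which places the prenyl group cis to the bridgehead methyl and the acyl group over the two-carbon bridge as in the target (9S).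

**Compound list**
1 | 2-methylbenzene-1,3,5-triol (2-methylphloroglucinol) | Cc1c(O)cc(O)cc1O | starting material
2 | 2-methylpropanoyl chloride (isobutyryl chloride) | CC(C)C(Cl)=O | starting material
3 | 1-(2,4,6-trihydroxy-3-methylphenyl)-2-methylpropan-1-one | CC(C)C(=O)c1c(O)cc(O)c(C)c1O | intermediate
4 | 1,3-dichlorobut-2-ene (E/Z mixture) | ClCC=C(C)Cl | starting material
5 | 1-[3-(3-chlorobut-2-en-1-yl)-2,4,6-trihydroxy-5-methylphenyl]-2-methylpropan-1-one | CC(C)C(=O)c1c(O)c(CC=C(C)Cl)c(O)c(C)c1O | intermediate
6 | 3-methylbut-2-en-1-yl acetate (prenyl acetate) | CC(=O)OCC=C(C)C | starting material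
7 | (6R)-2-(3-chlorobut-2-en-1-yl)-3,5-dihydroxy-6-methyl-6-(3-methylbut-2-en-1-yl)-4-(2-methylpropanoyl)cyclohexa-2,4-dien-1-one | O=C1C(CC=C(C)Cl)=C(O)C(C(=O)C(C)C)=C(O)[C@@]1(C)CC=C(C)C | intermediate
8 | (1S,3R,5R,7S)-3-acetyl-10-hydroxy-4,4,7-trimethyl-9-(2-methylpropanoyl)tricyclo[5.3.1.0^{1,5}]undec-9-ene-8,11-dione (3-epimer of 9) | CC(=O)[C@@H]1C[C@]23C(=O)[C@](C)(C[C@@H]2C1(C)C)C(=O)C(C(=O)C(C)C)=C3O | intermediate (not isolated)
9 | (1S,3S,5R,7S)-3-acetyl-10-hydroxy-4,4,7-trimethyl-9-(2-methylpropanoyl)tricyclo[5.3.1.0^{1,5}]undec-9-ene-8,11-dione | CC(=O)[C@H]1C[C@]23C(=O)[C@](C)(C[C@@H]2C1(C)C)C(=O)C(C(=O)C(C)C)=C3O | intermediate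
10 | (1R,3S,5R,7S,9S)-3-acetyl-4,4,7-trimethyl-9-(3-methylbut-2-en-1-yl)-9-(2-methylpropanoyl)tricyclo[5.3.1.0^{1,5}]undecane-8,10,11-trione | CC(=O)[C@H]1C[C@]23C(=O)[C@](C)(C[C@@H]2C1(C)C)C(=O)[C@](CC=C(C)C)(C(=O)C(C)C)C3=O | target

**Totals**
Total step count: 5. Longest linear sequence: 5 steps (1 → 3 → 5 → 7 → 9 → 10).

**Steps most likely to fail, each with a fallback**

Step 3 carries two risks: prenylation at the chlorobutenyl-bearing carbon instead of the methyl-bearing one, and insufficient enantioselectivity. The fallback replaces catalyst control by classical resolution. It sets out from 5: prenyl bromide with NaOMe in MeOH at 0 °C gives the racemic dearomatised dienone F1 (the regioisomer is removed by chromatography). The acidic triketone is crystallised with the appropriate enantiomer of 1-phenylethylamine to the less soluble diastereomeric 1-phenylethylammonium salt of the 6R dienone F2. Dilute HCl releases the free dienone, and the route is rejoined at 7.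

Step 4 may fail in three ways: the α-chloro radical may not be oxidised cleanly to the ketone, the acyl-bearing ring carbon may cyclise in competition, or the yield may be low (30–40 % is expected). The fallback uses an all-carbon radical terminator and cleaves it afterwards. It sets out from 3: prenyl bromide with aqueous KOH gives the ring-prenylated acylphloroglucinol F3. The Pd-catalysed dearomative prenylation of step 3 then gives the bis-prenyl dienone F4. Mn(OAc)3·2H2O with Cu(OAc)2·H2O in AcOH closes both rings and ends in the isopropenyl tricycle F5 (mixture of epimers at C3). OsO4 (cat.) and NaIO4 with 2,6-lutidine in dioxane–water cleave the 1,1-disubstituted alkene to the acetyl group, and the TsOH equilibration of step 4 rejoins the route at 9.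

Step 5 may give O-prenylation or the wrong face at C9. The fallback delivers the prenyl group intramolecularly by a sigmatropic shift. It sets out from 9: 3-chloro-3-methylbut-1-yne with CuCl2 (cat.) and DBU in MeCN at 0 °C gives the 1,1-dimethylpropargyl enol ether F6 (either enol oxygen serves). Semihydrogenation with H2 over Pd/CaCO3 poisoned with Pb(OAc)2 and quinoline gives the 1,1-dimethylallyl enol ether F7. Heating in PhMe at 80 °C triggers the Claisen [3,3] shift, which turns the reverse-prenyl ether into the linear C9-prenyl group on the exo face, and the route is rejoined at 10.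

**Further compounds**
F1 | step 3 | racemic 2-(3-chlorobut-2-en-1-yl)-3,5-dihydroxy-6-methyl-6-(3-methylbut-2-en-1-yl)-4-(2-methylpropanoyl)cyclohexa-2,4-dien-1-one | O=C1C(CC=C(C)Cl)=C(O)C(C(=O)C(C)C)=C(O)C1(C)CC=C(C)C
F2 | step 3 | 1-phenylethylammonium salt of the 6R dienone (enolate of 7; the SMILES omits the configuration of the amine) | O=C1C(CC=C(C)Cl)=C([O-])C(C(=O)C(C)C)=C(O)[C@@]1(C)CC=C(C)C.CC([NH3+])c1ccccc1
F3 | step 4 | 1-[2,4,6-trihydroxy-3-methyl-5-(3-methylbut-2-en-1-yl)phenyl]-2-methylpropan-1-one | CC(C)C(=O)c1c(O)c(CC=C(C)C)c(O)c(C)c1O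
F4 | step 4 | (6R)-3,5-dihydroxy-6-methyl-2,6-bis(3-methylbut-2-en-1-yl)-4-(2-methylpropanoyl)cyclohexa-2,4-dien-1-one | O=C1C(CC=C(C)C)=C(O)C(C(=O)C(C)C)=C(O)[C@@]1(C)CC=C(C)C
F5 | step 4 | (1S,5R,7S)-10-hydroxy-4,4,7-trimethyl-9-(2-methylpropanoyl)-3-(prop-1-en-2-yl)tricyclo[5.3.1.0^{1,5}]undec-9-ene-8,11-dione, mixture of epimers at C3 | CC(=C)C1C[C@]23C(=O)[C@](C)(C[C@@H]2C1(C)C)C(=O)C(C(=O)C(C)C)=C3O
F6 | step 5 | 10-O-(2-methylbut-3-yn-2-yl) enol ether of 9 | CC(=O)[C@H]1C[C@]23C(=O)[C@](C)(C[C@@H]2C1(C)C)C(=O)C(C(=O)C(C)C)=C3OC(C)(C)C#C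
F7 | step 5 | 10-O-(2-methylbut-3-en-2-yl) enol ether of 9 | CC(=O)[C@H]1C[C@]23C(=O)[C@](C)(C[C@@H]2C1(C)C)C(=O)C(C(=O)C(C)C)=C3OC(C)(C)C=C
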